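Each molecule of product has cost one molecule of partner: starting material reacts with catalyst intermediate A, which partner and free catalyst build, and the catalyst comes back while the partner doesn't.

| flask | starting material | partner | scavenger | free catalyst | remark | time |
|---|---|---|---|---|---|---|
| ash | 0.20 M | 0.12 M | 0.20 M | 0.14 mM | run made earlier |  |
| alder | 0.20 M | 0.18 M | 0.20 M | 0.28 mM | run made earlier |  |
| south-west | 0.20 M | 0.180 M | 0.300 M | 0.14 mM |  | 10 d |
| south | 0.20 M | 0.180 M | 0.200 M | 0.14 mM |  | 10 d |

- ash (time / d: starting material / %, product / %): 1.04: 68, 32; 2.08: 54, 53; 3.00: 42, 57; 4.00: 42, 58; 5.00: 42, 57; 6.00: 40, 63
- alder (time / d: starting material / %, product / %): 1.04: 41, 61; 2.08: 20, 79; 3.00: 16, 82; 4.00: 15, 88; 5.00: 11, 90; 6.00: 11, 92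

(standard deviation of a reading: 2 percentage points)

- released group is meant together with its idle adduct
- the numbers in the tables scatter by 2 percentage points (one standard deviation)
- what may be going on: partner + free catalyst <-> catalyst intermediate A; starting material + catalyst intermediate A -> catalyst intermediate B; catalyst intermediate B <-> released group + catalyst intermediate C; catalyst intermediate C <-> catalyst intermediate D; catalyst intermediate D <-> free catalyst + product; partner + released group <-> idle adduct; scavenger + released group -> scavenged by-product
- no earlier run changes the charge of scavenger; that part of a forecast is a guess

* part of the starting material that has reacted at the end, south-west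
* part of the starting material that has reacted at the end, south
* what raising the concentration of scavenger from its lowest to its highest value here does to the part of the starting material that has reacted (changes below 5 percentage points count as none) (it rises / it falls / no change)

Partner charge over starting-material charge gives 90.0 % in south and south-west. This is the partner ceiling f, the share of the starting material that the charged partner can pay for, with partner as the limiting reagent. The ash run supports it: its f is 60.0 %, and 60.0 % has reacted at its last reading. So f is the bound from above. The scavenger charges, 0.200 M in south and 0.300 M in south-west, both exceed the 0.180 M of partner, so no lower ceiling comes from them, though that stays a guess because no earlier run changes the scavenger.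

The bound from below comes from alder, which has the partner charge of south and twice its catalyst. Early on alder has reacted 59.0 % against 32.0 % in ash, so the clock seems to run with the catalyst, although ash also held less partner. On that clock, 10 d in south counts as 5.00 d in alder, where 89.0 % had reacted, give or take 2 percentage points. The bracket is therefore 89.0 % to 90.0 %, for both flasks.

The forecast gives 89 % (84 % to 92 %) for south-west, at the lower edge of that bracket, 88 % (83 % to 91 %) for south, just below it, and no change, and adds: “The scavenger effect is a guess, since no run varied it.”

South-west gives 89.1 % and south 89.1 %, a change of 0 points, so the answer on raising the scavenger is no change.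

    partner + free catalyst ⇌ catalyst intermediate A (K = 6.71 /M, k = 14400 /M/h)
    starting material + catalyst intermediate A → catalyst intermediate B (k = 866 /M/h)
    catalyst intermediate B ⇌ released group + catalyst intermediate C (K = 0.224 M, k = 392 /h)
    catalyst intermediate C ⇌ catalyst intermediate D (K = 2.02, k = 34.5 /h)
    catalyst intermediate D ⇌ free catalyst + product (K = 1.06 M, k = 8670 /h)
    partner + released group ⇌ idle adduct, settled at all times (K = 14.3 /M)
    scavenger + released group → scavenged by-product (k = 47.8 /M/h)

Scavenger left differs, 41 % of its charge in south-west against 11 % in south. The south-west gap of 0.90 points below f matches the partner still unbound there, 1.0 % of its charge, or 0.92 points of the starting material. The neighbouring flask is south-west with 0.072 M of partner, so its f is 36.0 %. At 10 d that neighbouring flask gives 36.0 %, with partner at 0 % and starting material at 64.0 %.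

The earlier runs and the new flask come from a simulation with made-up constants; noise was put on by code.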